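## Retrosynthetic overview

1. Target ⇐ triol 19 by late acylations: tiglate on C10 while the 4,6-diol is masked as a boronate, then the 4-hydroxybenzoate on C6.
2. H-5 and the C6 oxygen ⇐ C5=C6 alkene of diene-diol 16, by a hydrosilylation tethered to the C10 oxygen, then Tamao oxidation.
3. Seven-membered ring (formed second), quaternary C1 and C10 ⇐ key step: rhodium-vinylcarbenoid cyclopropanation of vinylcyclopentene 6 with siloxyvinyl diazoacetate 10, then divinylcyclopropane Cope rearrangement (formal [4+3]); the ester becomes the C8 methyl.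
4. Five-membered ring (formed first) ⇐ (R)-terpinen-4-ol by ozonolysis / aldol ring contraction; C4 comes from the chiral pool.
5. 10 ⇐ ethyl diazoacetate + silyloxyacetaldehyde.

Assumption: (R)-(−)-terpinen-4-ol is taken as commercially available in ≥98% ee; a lot of lower ee is upgraded at step 7, where the catalyst turns the minor enantiomer into a separable diastereomer.

Numbering in names of bicyclic compounds is daucane numbering: C1 (ring fusion, bears methyl C15), C2, C3, C4 (carbinol, bears isopropyl), C5 (ring-fusion CH), C6 to C10 (seven-membered ring), C14 (carbon on C8). β is the face of the C15 methyl. In every bicyclic compound the C15 methyl and the isopropyl group are β and the C4 oxygen is α.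

## Route

Step 1
Reactants: 1 (R)-(−)-terpinen-4-ol
Product: 2 triethyl{[(1R)-4-methyl-1-(propan-2-yl)cyclohex-3-en-1-yl]oxy}silane
Conditions: Et3SiOTf, 2,6-lutidine, CH2Cl2, 0 °C
Reagents that add atoms: triethylsilyl trifluoromethanesulfonate, CC[Si](CC)(CC)OS(=O)(=O)C(F)(F)F
Why: Silyl triflate silylation of the hindered tertiary alcohol leaves the chiral-pool C4 centre untouched; the silyl ether later stops this oxygen from leaving in the aldol condensation and from O–H insertion by the carbenoid.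

Step 2
Reactants: 2 triethyl{[(1R)-4-methyl-1-(propan-2-yl)cyclohex-3-en-1-yl]oxy}silane
Product: 4 (3R)-6-oxo-3-(propan-2-yl)-3-[(triethylsilyl)oxy]heptanal, via secondary ozonide 3 (not isolated)
Conditions: O3, CH2Cl2, −78 °C; then Me2S, −78 °C → rt
Reagents that add atoms: ozone, [O-][O+]=O
Why: Ozonolysis (Criegee mechanism) of the only alkene with reductive work-up unmasks the C1 methyl ketone and the C6 aldehyde without touching C4.

Step 3
Reactants: 4 (3R)-6-oxo-3-(propan-2-yl)-3-[(triethylsilyl)oxy]heptanal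
Product: 5 (5S)-2-methyl-5-(propan-2-yl)-5-[(triethylsilyl)oxy]cyclopent-1-ene-1-carbaldehyde
Conditions: piperidine (0.3 equiv), AcOH (0.3 equiv), 4 Å MS, toluene, 60 °C
Reagents that add atoms: none
Why: Intramolecular aldol condensation through the aldehyde enamine (the regiochemistry known for 3-substituted 6-oxoheptanals under secondary amine/acid catalysis) closes the five-membered ring by C5–C1 bond formation, and E1cB loss of the new free C1 hydroxyl, not of the silylated C4 oxygen, gives the enal; no stereocentre is formed.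

Step 4
Reactants: 5 (5S)-2-methyl-5-(propan-2-yl)-5-[(triethylsilyl)oxy]cyclopent-1-ene-1-carbaldehyde
Product: 6 {[(1S)-2-ethenyl-3-methyl-1-(propan-2-yl)cyclopent-2-en-1-yl]oxy}triethylsilane
Conditions: Ph3PCH3Br, KN(SiMe3)2, THF, 0 °C → rt
Reagents that add atoms: methyltriphenylphosphonium bromide, C[P+](c1ccccc1)(c1ccccc1)c1ccccc1.[Br-]
Why: Wittig methylenation of the aldehyde gives the 1-vinyl-2-methylcyclopentene whose unhindered terminal alkene is the cyclopropanation site; no stereocentre is affected.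

Step 5
Reactants: 7 ethyl diazoacetate; 8 [(tert-butyldimethylsilyl)oxy]acetaldehyde
Product: 9 ethyl 4-[(tert-butyldimethylsilyl)oxy]-2-diazo-3-hydroxybutanoate (racemic)
Conditions: DBU (10 mol %), MeCN, rt
Reagents that add atoms: none
Why: Base-catalysed aldol-type addition of the C–H acidic diazoacetate to the aldehyde; the racemic carbinol centre is removed in step 6.

Step 6
Reactants: 9 ethyl 4-[(tert-butyldimethylsilyl)oxy]-2-diazo-3-hydroxybutanoate
Product: 10 ethyl (3E)-4-[(tert-butyldimethylsilyl)oxy]-2-diazobut-3-enoate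
Conditions: POCl3, Et3N, CH2Cl2, 0 °C; used at once
Reagents that add atoms: none
Why: Dehydration of the β-hydroxy-α-diazo ester through its dichlorophosphate (the standard elimination route to vinyldiazoacetates) gives the conjugated, thermodynamically preferred E enol ether.

Step 7
Reactants: 6 {[(1S)-2-ethenyl-3-methyl-1-(propan-2-yl)cyclopent-2-en-1-yl]oxy}triethylsilane; 10 ethyl (3E)-4-[(tert-butyldimethylsilyl)oxy]-2-diazobut-3-enoate
Product: 12 ethyl 10α-[(tert-butyldimethylsilyl)oxy]-4α-[(triethylsilyl)oxy]dauca-5,8-dien-14-oate, via cis-divinylcyclopropane 11 (not isolated)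
Conditions: Rh2(S-DOSP)4 [dirhodium tetrakis((S)-N-(4-dodecylbenzenesulfonyl)prolinate)] (2 mol %), 10 (1.6 equiv, slow addition), 2,2-dimethylbutane, −40 °C → rt; then toluene, 80 °C
Reagents that add atoms: none
Why: Tandem cyclopropanation/Cope rearrangement (formal [4+3] cycloaddition of a rhodium vinylcarbenoid): the donor/acceptor carbenoid adds only to the monosubstituted vinyl group, placing the two alkenyl groups cis, with the catalyst choosing the alkene face (the same sense that Rh2(S-DOSP)4 gives with styrene, so 11 is 1R,2S); the boat Cope transition state then bonds C10 to C1 on the face syn to the C4 silyloxy group and anti to isopropyl, and the inward methyl on C1 and the outward (E) silyloxy on C10 end up trans, which sets the quaternary C1 and C10 together.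

Step 8
Reactants: 12 ethyl 10α-[(tert-butyldimethylsilyl)oxy]-4α-[(triethylsilyl)oxy]dauca-5,8-dien-14-oate
Product: 13 10α-[(tert-butyldimethylsilyl)oxy]-4α-[(triethylsilyl)oxy]dauca-5,8-dien-14-ol
Conditions: i-Bu2AlH (2.5 equiv), CH2Cl2, −78 °C
Reagents that add atoms: none
Why: 1,2-Reduction of the conjugated ester by the aluminium hydride at low temperature gives the primary allylic alcohol; no stereocentre is affected.

Step 9
Reactants: 13 10α-[(tert-butyldimethylsilyl)oxy]-4α-[(triethylsilyl)oxy]dauca-5,8-dien-14-ol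
Product: 15 10α-[(tert-butyldimethylsilyl)oxy]-4α-[(triethylsilyl)oxy]dauca-5,8-diene, via allylic mesylate 14 (not isolated)
Conditions: MsCl, Et3N, CH2Cl2, −40 °C; then LiBHEt3, THF, −78 → 0 °C
Reagents that add atoms: none
Why: Mesylation followed by SN2 hydride displacement at the unhindered primary allylic carbon (attack at the CH2 terminus avoids SN2′ transposition) turns CH2OH into the C8 methyl group and leaves the C8=C9 alkene in place.

Step 10
Reactants: 15 10α-[(tert-butyldimethylsilyl)oxy]-4α-[(triethylsilyl)oxy]dauca-5,8-diene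
Product: 16 dauca-5,8-diene-4α,10α-diol
Conditions: n-Bu4NF (3 equiv), THF, 0 °C → rt
Reagents that add atoms: none
Why: Fluoride-mediated desilylation removes both silyl ethers under basic conditions that do not ionise the tertiary allylic C4 alcohol.

Step 11
Reactants: 16 dauca-5,8-diene-4α,10α-diol
Product: 18 cyclic siloxane 6α,10α-[oxy(dimethylsilanediyl)]-5αH-dauc-8-en-4α-ol (Si on C6; O on C10), via dimethylsilyl ether 17 (not isolated)
Conditions: HMe2SiCl (1.05 equiv), Et3N, CH2Cl2, −20 °C; filter, concentrate; then Pt2[(CH2=CHSiMe2)2O]3 (1 mol %), toluene, 60 °C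
Reagents that add atoms: chlorodimethylsilane, C[SiH](C)Cl
Why: Selective silylation of the secondary C10 hydroxyl, then platinum-catalysed intramolecular hydrosilylation (Tamao type, Chalk–Harrod syn addition): anchored on the α oxygen at C10, the Si–H reaches C5=C6 only from the α face, silicon bonds to the CH terminus C6 (6-endo, because C5 is fully substituted between two quaternary carbons) and hydrogen goes to C5, which sets H-5 α (trans ring fusion) and the C6 configuration in one event.

Step 12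
Reactants: 18 cyclic siloxane 6α,10α-[oxy(dimethylsilanediyl)]-5αH-dauc-8-en-4α-ol
Product: 19 5αH-dauc-8-ene-4α,6α,10α-triol
Conditions: 30% aq. H2O2, KF, KHCO3, THF–MeOH (1:1), rt
Reagents that add atoms: hydrogen peroxide, OO
Why: Tamao–Fleming oxidation replaces the C6–Si bond by C6–OH with retention of configuration, giving the 6α-hydroxyl, and releases the C10 hydroxyl.

Step 13
Reactants: 19 5αH-dauc-8-ene-4α,6α,10α-triol
Product: 22 4α,6α-dihydroxy-5αH-dauc-8-en-10α-yl (2E)-2-methylbut-2-enoate, via phenylboronate 20 (not isolated), via tigloylated phenylboronate 21 (not isolated)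
Conditions: PhB(OH)2 (1.05 equiv), MgSO4, CH2Cl2, rt; then (E)-2-methylbut-2-enoyl chloride, pyridine, DMAP (cat.), 0 °C → rt; then aq. sorbitol/Na2CO3 wash
Reagents that add atoms: (E)-2-methylbut-2-enoyl chloride, C/C=C(\C)C(Cl)=O
Why: The syn 4α,6α-1,3-diol is masked in situ as its six-membered cyclic phenylboronate, so DMAP-catalysed acylation can occur only at the C10 hydroxyl, and hydrolytic work-up frees the diol; the E (tiglate) geometry is the stable one and is kept.

Step 14
Reactants: 22 4α,6α-dihydroxy-5αH-dauc-8-en-10α-yl (2E)-2-methylbut-2-enoate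
Product: 23 6α-[(4-acetoxybenzoyl)oxy]-4α-hydroxy-5αH-dauc-8-en-10α-yl (2E)-2-methylbut-2-enoate
Conditions: 4-acetoxybenzoic acid, DCC, DMAP (cat.), CH2Cl2, rt
Reagents that add atoms: 4-acetoxybenzoic acid, CC(=O)Oc1ccc(cc1)C(O)=O
Why: Steglich esterification acylates the secondary C6 hydroxyl and leaves the tertiary, isopropyl-flanked C4 hydroxyl untouched; no stereocentre is involved.

Step 15
Reactants: 23 6α-[(4-acetoxybenzoyl)oxy]-4α-hydroxy-5αH-dauc-8-en-10α-yl (2E)-2-methylbut-2-enoate
Product: 24 CNP0273650.6, 4α-hydroxy-6α-[(4-hydroxybenzoyl)oxy]-5αH-dauc-8-en-10α-yl (2E)-2-methylbut-2-enoate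
Conditions: pyrrolidine (2 equiv), CH2Cl2, 0 °C → rt
Reagents that add atoms: none
Why: Aminolysis of the activated aryl acetate is far faster than attack on the hindered alkyl tiglate and benzoate esters, so only the phenol is released.

## Compound list

1 | (R)-(−)-terpinen-4-ol, (1R)-4-methyl-1-(propan-2-yl)cyclohex-3-en-1-ol | CC1=CC[C@@](O)(C(C)C)CC1 | starting material
2 | triethyl{[(1R)-4-methyl-1-(propan-2-yl)cyclohex-3-en-1-yl]oxy}silane | CC1=CC[C@@](O[Si](CC)(CC)CC)(C(C)C)CC1 | intermediate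
3 | secondary ozonide (1,2,4-trioxolane) of 2, mixture at the two ozonide carbons | CC12CC[C@](O[Si](CC)(CC)CC)(C(C)C)CC(OO1)O2 | intermediate
4 | (3R)-6-oxo-3-(propan-2-yl)-3-[(triethylsilyl)oxy]heptanal | CC(=O)CC[C@](O[Si](CC)(CC)CC)(C(C)C)CC=O | intermediate
5 | (5S)-2-methyl-5-(propan-2-yl)-5-[(triethylsilyl)oxy]cyclopent-1-ene-1-carbaldehyde | CC1=C(C=O)[C@@](O[Si](CC)(CC)CC)(C(C)C)CC1 | intermediate
6 | {[(1S)-2-ethenyl-3-methyl-1-(propan-2-yl)cyclopent-2-en-1-yl]oxy}triethylsilane | CC1=C(C=C)[C@@](O[Si](CC)(CC)CC)(C(C)C)CC1 | intermediate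
7 | ethyl diazoacetate | CCOC(=O)C=[N+]=[N-] | starting material
8 | [(tert-butyldimethylsilyl)oxy]acetaldehyde | O=CCO[Si](C)(C)C(C)(C)C | starting material
9 | ethyl 4-[(tert-butyldimethylsilyl)oxy]-2-diazo-3-hydroxybutanoate (racemic) | CCOC(=O)C(=[N+]=[N-])C(O)CO[Si](C)(C)C(C)(C)C | intermediate
10 | ethyl (3E)-4-[(tert-butyldimethylsilyl)oxy]-2-diazobut-3-enoate | CCOC(=O)C(=[N+]=[N-])/C=C/O[Si](C)(C)C(C)(C)C | intermediate
11 | ethyl (1R,2S)-1-[(E)-2-{[tert-butyl(dimethyl)silyl]oxy}ethenyl]-2-[(5S)-2-methyl-5-(propan-2-yl)-5-(triethylsilyloxy)cyclopent-1-en-1-yl]cyclopropane-1-carboxylate (the two alkenyl groups cis) | CCOC(=O)[C@]1(/C=C/O[Si](C)(C)C(C)(C)C)C[C@H]1C2=C(C)CC[C@]2(O[Si](CC)(CC)CC)C(C)C | intermediate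
12 | ethyl 10α-[(tert-butyldimethylsilyl)oxy]-4α-[(triethylsilyl)oxy]dauca-5,8-dien-14-oate | CC(C)(C)[Si](C)(C)O[C@@H]1C=C(C(=O)OCC)CC=C2[C@]1(C)CC[C@]2(O[Si](CC)(CC)CC)C(C)C | intermediate
13 | 10α-[(tert-butyldimethylsilyl)oxy]-4α-[(triethylsilyl)oxy]dauca-5,8-dien-14-ol | CC(C)(C)[Si](C)(C)O[C@@H]1C=C(CO)CC=C2[C@]1(C)CC[C@]2(O[Si](CC)(CC)CC)C(C)C | intermediate
14 | 10α-[(tert-butyldimethylsilyl)oxy]-4α-[(triethylsilyl)oxy]dauca-5,8-dien-14-yl methanesulfonate | CC(C)(C)[Si](C)(C)O[C@@H]1C=C(COS(C)(=O)=O)CC=C2[C@]1(C)CC[C@]2(O[Si](CC)(CC)CC)C(C)C | intermediate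
15 | 10α-[(tert-butyldimethylsilyl)oxy]-4α-[(triethylsilyl)oxy]dauca-5,8-diene | CC(C)(C)[Si](C)(C)O[C@@H]1C=C(C)CC=C2[C@]1(C)CC[C@]2(O[Si](CC)(CC)CC)C(C)C | intermediate
16 | dauca-5,8-diene-4α,10α-diol | O[C@@H]1C=C(C)CC=C2[C@]1(C)CC[C@]2(O)C(C)C | intermediate
17 | 10α-[(dimethylsilyl)oxy]dauca-5,8-dien-4α-ol | C[SiH](C)O[C@@H]1C=C(C)CC=C2[C@]1(C)CC[C@]2(O)C(C)C | intermediate
18 | cyclic siloxane 6α,10α-[oxy(dimethylsilanediyl)]-5αH-dauc-8-en-4α-ol (Si on C6, O on C10) | C[Si]3(C)O[C@@H]1C=C(C)C[C@H]3[C@@H]2[C@]1(C)CC[C@]2(O)C(C)C | intermediate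
19 | 5αH-dauc-8-ene-4α,6α,10α-triol | O[C@@H]1C=C(C)C[C@H](O)[C@@H]2[C@]1(C)CC[C@]2(O)C(C)C | intermediate
20 | 4α,6α-O-(phenylboranediyl)-5αH-dauc-8-ene-4α,6α,10α-triol | O[C@@H]1C=C(C)C[C@H]3[C@@H]2[C@]1(C)CC[C@]2(OB(O3)c4ccccc4)C(C)C | intermediate
21 | 4α,6α-O-(phenylboranediyl)-4α,6α-dihydroxy-5αH-dauc-8-en-10α-yl (2E)-2-methylbut-2-enoate | C/C=C(\C)C(=O)O[C@@H]1C=C(C)C[C@H]3[C@@H]2[C@]1(C)CC[C@]2(OB(O3)c4ccccc4)C(C)C | intermediate
22 | 4α,6α-dihydroxy-5αH-dauc-8-en-10α-yl (2E)-2-methylbut-2-enoate | C/C=C(\C)C(=O)O[C@@H]1C=C(C)C[C@H](O)[C@@H]2[C@]1(C)CC[C@]2(O)C(C)C | intermediate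
23 | 6α-[(4-acetoxybenzoyl)oxy]-4α-hydroxy-5αH-dauc-8-en-10α-yl (2E)-2-methylbut-2-enoate | C/C=C(\C)C(=O)O[C@@H]1C=C(C)C[C@H](OC(=O)c2ccc(OC(C)=O)cc2)[C@@H]2[C@]1(C)CC[C@]2(O)C(C)C | intermediate
24 | CNP0273650.6, [(3S,3aS,4S,8R,8aS)-3-hydroxy-6,8a-dimethyl-8-{[(2E)-2-methylbut-2-enoyl]oxy}-3-(propan-2-yl)-1,2,3,3a,4,5,8,8a-octahydroazulen-4-yl] 4-hydroxybenzoate | C/C=C(\C)C(=O)O[C@@H]1C=C(C)C[C@H](OC(=O)c2ccc(O)cc2)[C@@H]2[C@]1(C)CC[C@]2(O)C(C)C | target

## Count and risks

Total step count: 15. Longest linear sequence: 13 steps (steps 1–4 and 7–15 from 1); steps 5–6 form the two-step side branch to 10.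

Three steps most likely to fail:

**Step 7 (tandem cyclopropanation/Cope).** The risks are the lability of the electron-rich diazo partner 10, the sense and level of catalyst control on a chiral diene, and a Cope rearrangement that must form a quaternary centre with an inward methyl group. The fallback sets out from 6 (with 7 as the source of a different carbene partner) and comes back at 12; it takes the C10 oxygen out of the cycloaddition. Compound 7 and acetaldehyde give, under DBU, ethyl 2-diazo-3-hydroxybutanoate F1. Dehydration with POCl3/Et3N gives the parent vinyldiazoacetate ethyl 2-diazobut-3-enoate F2. With 6 and Rh2(S-DOSP)4, the same cyclopropanation/Cope sequence gives ethyl 4α-[(triethylsilyl)oxy]dauca-5,8-dien-14-oate F3. γ-Deprotonation with LiN(i-Pr)2 and trapping of the dienolate at C8 with PhSeCl give ethyl 8α-(phenylselanyl)-4α-[(triethylsilyl)oxy]dauca-5,9-dien-14-oate F4. Oxidation with H2O2/pyridine gives the selenoxide, which undergoes a suprafacial [2,3]-sigmatropic shift to the C10 selenenate and on hydrolysis gives ethyl 10α-hydroxy-4α-[(triethylsilyl)oxy]dauca-5,8-dien-14-oate F5. Silylation with TBSCl/imidazole returns 12.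

**Step 11 (tethered hydrosilylation).** The risks are 6-endo closure onto a trisubstituted alkene between two quaternary carbons, platinum-mediated alkene isomerisation, and dehydrogenative coupling with the free C4 hydroxyl. The fallback sets out from 16 and comes back at 19; it seeks the same α-face syn delivery with a phosphorus tether and boron. The secondary C10 hydroxyl of 16 is converted with Ph2PCl/Et3N into 10α-[(diphenylphosphanyl)oxy]dauca-5,8-dien-4α-ol F6. Its trivalent phosphorus binds the cationic rhodium catalyst [Rh(nbd)(Ph2P(CH2)4PPh2)]BF4 and directs syn hydroboration with catecholborane to the α face, boron going to the less substituted C6. Oxidative work-up with NaOH/H2O2 (retention at C6) gives 4α,6α-dihydroxy-5αH-dauc-8-en-10α-yl diphenylphosphinate F7. Cleavage of the phosphinate with LiAlH4 gives 19.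

**Step 3 (aldol condensation).** The risks are a hindered enamine carbon next to the quaternary C4 and competing β-elimination of the silyloxy group. The fallback sets out from 4 and comes back at 5; it separates C–C bond formation from dehydration. Compound 4 is cyclised by a proline-catalysed 5-enolexo aldol addition that stops at the tertiary aldol 2-hydroxy-2-methyl-5-(propan-2-yl)-5-[(triethylsilyl)oxy]cyclopentane-1-carbaldehyde F8 (mixture at the two new centres, both lost in the next operation). This is dehydrated by syn elimination with Burgess reagent (methyl N-(triethylammoniosulfonyl)carbamate), which can engage only the free C1 hydroxyl and the acidic C5–H, to return 5.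

## Further compounds

F1 | step 7 | ethyl 2-diazo-3-hydroxybutanoate (racemic) | CCOC(=O)C(=[N+]=[N-])C(C)O
F2 | step 7 | ethyl 2-diazobut-3-enoate | CCOC(=O)C(=[N+]=[N-])C=C
F3 | step 7 | ethyl 4α-[(triethylsilyl)oxy]dauca-5,8-dien-14-oate | C1C=C(C(=O)OCC)CC=C2[C@]1(C)CC[C@]2(O[Si](CC)(CC)CC)C(C)C
F4 | step 7 | ethyl 8α-(phenylselanyl)-4α-[(triethylsilyl)oxy]dauca-5,9-dien-14-oate | C1=C[C@@]([Se]c3ccccc3)(C(=O)OCC)CC=C2[C@]1(C)CC[C@]2(O[Si](CC)(CC)CC)C(C)C
F5 | step 7 | ethyl 10α-hydroxy-4α-[(triethylsilyl)oxy]dauca-5,8-dien-14-oate | O[C@@H]1C=C(C(=O)OCC)CC=C2[C@]1(C)CC[C@]2(O[Si](CC)(CC)CC)C(C)C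
F6 | step 11 | 10α-[(diphenylphosphanyl)oxy]dauca-5,8-dien-4α-ol | O([C@@H]1C=C(C)CC=C2[C@]1(C)CC[C@]2(O)C(C)C)P(c3ccccc3)c3ccccc3
F7 | step 11 | 4α,6α-dihydroxy-5αH-dauc-8-en-10α-yl diphenylphosphinate | O([C@@H]1C=C(C)C[C@H](O)[C@@H]2[C@]1(C)CC[C@]2(O)C(C)C)P(=O)(c3ccccc3)c3ccccc3
F8 | step 3 | 2-hydroxy-2-methyl-5-(propan-2-yl)-5-[(triethylsilyl)oxy]cyclopentane-1-carbaldehyde (5S at the silyloxy carbon, mixture at the other two centres) | CC1(O)CC[C@](O[Si](CC)(CC)CC)(C(C)C)C1C=O
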